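**Plan**
- Numbering: the chain is C1–C13 (C1 benzylic CH2, C2 CH–OAc, C8 C=O) and the ring carries the chain at C1', OH at C3' and OMe at C5'. The enabling feature is this all-meta benzene ring with two unlike oxygens. C3'–OH reads as a former ketene carbonyl carbon and C5'–OMe as a former ynol ether carbon, so the ring is assembled with its oxygens already distinct.
- Cuts, in order:
  (a) C8 ketone back to its dioxolane;
  (b) ring bonds C3'–C4' and C5'–C6' (benzannulation, C2'–C3' reclosing) back to a 3-alkylcyclobutenone and methoxyacetylene;
  (c) the four-membered ring back to a terminal alkyne and dichloroketene;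
  (d) C1–C2 back to 7-oxododecanal and an allenylboronate;
  (e) C2 and C8 rejoined as the C=C of 1-pentylcycloheptene;
  (f) C8–C9 back to cycloheptanone and a pentyl Grignard reagent.
- Forward order: C8–C9 bond, opening of the seven-membered ring, C1–C2 bond, cyclobutenone ring, benzene ring, ketal hydrolysis.
- One protecting group is used, a dioxolane at C8, because dichloroketene generated with zinc (ZnCl2 present) adds to and acylates enolisable dialkyl ketones. Methoxyacetylene is prepared in one step because it is not a dependable catalogue item.
- Stereochemistry: C2 (R), the only stereocentre, is set by a chiral phosphoric acid-catalysed propargylboration of the aldehyde and is not touched afterwards.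

Key step: step 10

Assumption: the (S)-configured phosphoric acid is taken to deliver the propargyl group to the Si face of the aliphatic aldehyde, the mirror image of the Re-face delivery established for the (R)-acid; if the sense were reversed on this substrate, the antipodal acid would be used.

Step 1
Reactants: 1 cycloheptanone; 2 pentylmagnesium bromide
Product: 4 1-pentylcycloheptan-1-ol, via bromomagnesium alkoxide 3 (not isolated)
Conditions: 2 (1.2 equiv), Et2O, 0 °C to rt; then sat. aq NH4Cl
Reagents that add atoms: none
Why: Grignard 1,2-addition of a primary alkylmagnesium halide to an unhindered cyclic ketone forms the C8–C9 bond and creates no stereocentre.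

Step 2
Reactants: 4 1-pentylcycloheptan-1-ol
Product: 5 1-pentylcyclohept-1-ene
Conditions: p-toluenesulfonic acid monohydrate (cat.), toluene, reflux, Dean–Stark
Reagents that add atoms: none
Why: Acid-catalysed E1 dehydration of a tertiary alcohol under equilibrating conditions should favour the endocyclic trisubstituted alkene of the seven-membered ring, and any exocyclic isomer would end after step 3 as volatile cycloheptanone and pentanal that are easily removed.

Step 3
Reactants: 5 1-pentylcyclohept-1-ene
Product: 7 7-oxododecanal, via secondary ozonide 6 (not isolated)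
Conditions: O3, CH2Cl2, −78 °C; then PPh3, −78 °C to rt
Reagents that add atoms: ozone, [O-][O+]=O
Why: Ozonolysis with reductive work-up cleaves the only C=C bond, turning the substituted carbon into the C8 ketone and the CH carbon into the C2 aldehyde with five CH2 groups between them.

Step 4
Reactants: 7 7-oxododecanal; 8 allenylboronic acid pinacol ester
Product: 10 (R)-12-hydroxypentadec-14-yn-6-one, via pinacol borate ester 9 (not isolated)
Conditions: 8 (1.5 equiv), (S)-3,3'-bis(2,4,6-triisopropylphenyl)-1,1'-binaphthalene-2,2'-diyl hydrogen phosphate (10 mol %), 4 Å MS, toluene, −20 °C; then H2O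
Reagents that add atoms: none
Why: In this Brønsted acid-catalysed asymmetric propargylboration the chiral acid activates the boronate by hydrogen bonding to a pinacol oxygen, the allenyl γ-carbon attacks the Si face of the aldehyde through a closed six-membered SE2' transition state to set C2 as (R), and the unactivated ketone does not react with the boronate.

Step 5
Reactants: 10 (R)-12-hydroxypentadec-14-yn-6-one
Product: 11 (R)-9-(2-pentyl-1,3-dioxolan-2-yl)non-1-yn-4-ol
Conditions: ethylene glycol (5 equiv), p-toluenesulfonic acid monohydrate (cat.), benzene, reflux, Dean–Stark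
Reagents that add atoms: ethylene glycol, OCCO
Why: Acid-catalysed ketalisation with azeotropic removal of water masks the C8 ketone ahead of the ketene chemistry, and it is run before acetylation so that no ester is exposed to glycol and acid.

Step 6
Reactants: 11 (R)-9-(2-pentyl-1,3-dioxolan-2-yl)non-1-yn-4-ol
Product: 12 (R)-9-(2-pentyl-1,3-dioxolan-2-yl)non-1-yn-4-yl acetate
Conditions: Ac2O, pyridine, 4-(dimethylamino)pyridine (cat.), CH2Cl2, rt
Reagents that add atoms: acetic anhydride, CC(=O)OC(C)=O
Why: Nucleophile-catalysed O-acylation installs the acetate of the target with retention at C2 (the C–O bond is not broken) and removes the free OH that an acid chloride or a ketene would otherwise acylate.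

Step 7
Reactants: 12 (R)-9-(2-pentyl-1,3-dioxolan-2-yl)non-1-yn-4-yl acetate; 13 trichloroacetyl chloride
Product: 15 (R)-1-(4,4-dichloro-3-oxocyclobut-1-en-1-yl)-7-(2-pentyl-1,3-dioxolan-2-yl)heptan-2-yl acetate, via dichloroketene 14 (not isolated)
Conditions: 13 (2 equiv, slow addition), Zn–Cu couple (3 equiv), Et2O–DME, rt
Reagents that add atoms: none
Why: In this ketene–alkyne [2+2] cycloaddition the electrophilic carbonyl carbon of dichloroketene bonds to the terminal alkyne CH and the CCl2 carbon to the substituted alkyne carbon, giving the 3-alkyl-4,4-dichlorocyclobutenone, while DME ties up the ZnCl2 that could otherwise attack the dioxolane.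

Step 8
Reactants: 15 (R)-1-(4,4-dichloro-3-oxocyclobut-1-en-1-yl)-7-(2-pentyl-1,3-dioxolan-2-yl)heptan-2-yl acetate
Product: 17 (R)-1-(3-oxocyclobut-1-en-1-yl)-7-(2-pentyl-1,3-dioxolan-2-yl)heptan-2-yl acetate, via 4-chlorocyclobutenone 16 (not isolated)
Conditions: Zn dust, AcOH, TMEDA (6 equiv each), EtOH, 0 °C to rt
Reagents that add atoms: none
Why: Stepwise reductive dechlorination of the α,α-dichloro ketone by zinc in an amine-buffered acetic acid medium is the standard way to 3-alkylcyclobutenones, and the buffer should spare the ring C=C bond, the dioxolane and the acetate.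

Step 9
Reactants: 18 chloroacetaldehyde dimethyl acetal
Product: 21 methoxyacetylene, via 1-chloro-2-methoxyethene 19 (not isolated), via sodium methoxyacetylide 20 (not isolated)
Conditions: NaNH2 (3 equiv), liquid NH3, −33 °C; NH3 evaporated; then cold sat. aq NaCl, distilled into a −78 °C trap
Reagents that add atoms: none
Why: Double base-induced 1,2-elimination (loss of methanol, then of HCl) from a β-chloro acetal is the standard preparation of alkoxyacetylenes, the third equivalent of base holding the product as its acetylide until the cold aqueous quench.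

Step 10
Reactants: 17 (R)-1-(3-oxocyclobut-1-en-1-yl)-7-(2-pentyl-1,3-dioxolan-2-yl)heptan-2-yl acetate; 21 methoxyacetylene
Product: 26 (R)-1-(3-hydroxy-5-methoxyphenyl)-7-(2-pentyl-1,3-dioxolan-2-yl)heptan-2-yl acetate, via vinylketene 22 (not isolated), via 4-alkenyl-3-methoxycyclobutenone 23 (not isolated), via dienylketene 24 (not isolated), via cyclohexadienone 25 (not isolated)
Conditions: 21 (3 equiv), toluene, sealed tube, 80 °C
Reagents that add atoms: none
Why: Heat reversibly opens 17 by conrotatory four-electron cleavage of its C(=O)–CH2 bond to vinylketene 22, which the electron-rich alkyne 21 intercepts in a [2+2] cycloaddition that makes C3'–C4' and C5'–C6' and gives 23. A second four-electron opening of 23 leads to dienylketene 24, whose six-electron electrocyclisation between the terminal =CH2 and the ketene carbon (C2'–C3') closes the only lasting new ring, the six-membered carbocycle, as dienone 25, and enolisation gives phenol 26. This is the Danheiser benzannulation, and its closest known cases are 3-alkylcyclobutenones with alkoxyacetylenes giving 5-alkylresorcinol monoethers. No stereocentre is created in 26 (the one in 23 vanishes on ring opening), and C2, separated from the reacting atoms by a CH2 group, stays (R). The selectivity needed is regiochemical and is secured by the polarised ynol ether: its unsubstituted carbon is the nucleophile that attacks the ketene carbonyl carbon, so C–OMe ends meta to C–OH, and the alkyl group at C3 of the cyclobutenone ends meta to both. An excess of 21, which has no β-hydrogen for a retro-ene loss, should keep the vinylketene from being captured by the phenol as it forms, and the neutral medium should leave acetate and dioxolane alone.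

Step 11
Reactants: 26 (R)-1-(3-hydroxy-5-methoxyphenyl)-7-(2-pentyl-1,3-dioxolan-2-yl)heptan-2-yl acetate
Product: 27 (R)-1-(3-hydroxy-5-methoxyphenyl)-8-oxotridecan-2-yl acetate
Conditions: 1 M aq HCl, THF, rt
Reagents that add atoms: water, O
Why: Mild acid-catalysed hydrolysis of a dialkyl ketone dioxolane releases the C8 ketone under conditions that a secondary acetate, a phenol and an aryl methyl ether tolerate, and C2 is not involved.

**Compound list**
1 | cycloheptanone | O=C1CCCCCC1 | starting material
2 | pentylmagnesium bromide | CCCCC[Mg]Br | starting material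
3 | bromomagnesium 1-pentylcycloheptan-1-olate | CCCCCC1(O[Mg]Br)CCCCCC1 | intermediate
4 | 1-pentylcycloheptan-1-ol | CCCCCC1(O)CCCCCC1 | intermediate
5 | 1-pentylcyclohept-1-ene | CCCCCC1=CCCCCC1 | intermediate
6 | 1-pentyl-8,9,10-trioxabicyclo[5.2.1]decane (secondary ozonide) | CCCCCC12CCCCCC(OO1)O2 | intermediate
7 | 7-oxododecanal | CCCCCC(=O)CCCCCC=O | intermediate
8 | allenylboronic acid pinacol ester | C=C=CB1OC(C)(C)C(C)(C)O1 | starting material
9 | (R)-12-[(4,4,5,5-tetramethyl-1,3,2-dioxaborolan-2-yl)oxy]pentadec-14-yn-6-one | CCCCCC(=O)CCCCC[C@H](CC#C)OB1OC(C)(C)C(C)(C)O1 | intermediate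
10 | (R)-12-hydroxypentadec-14-yn-6-one | CCCCCC(=O)CCCCC[C@H](CC#C)O | intermediate
11 | (R)-9-(2-pentyl-1,3-dioxolan-2-yl)non-1-yn-4-ol | CCCCCC1(OCCO1)CCCCC[C@H](CC#C)O | intermediate
12 | (R)-9-(2-pentyl-1,3-dioxolan-2-yl)non-1-yn-4-yl acetate | CCCCCC1(OCCO1)CCCCC[C@H](CC#C)OC(C)=O | intermediate
13 | trichloroacetyl chloride | ClC(Cl)(Cl)C(Cl)=O | starting material
14 | dichloroketene | ClC(Cl)=C=O | intermediate
15 | (R)-1-(4,4-dichloro-3-oxocyclobut-1-en-1-yl)-7-(2-pentyl-1,3-dioxolan-2-yl)heptan-2-yl acetate | CCCCCC1(OCCO1)CCCCC[C@H](CC2=CC(=O)C2(Cl)Cl)OC(C)=O | intermediate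
16 | (2R)-1-(4-chloro-3-oxocyclobut-1-en-1-yl)-7-(2-pentyl-1,3-dioxolan-2-yl)heptan-2-yl acetate (both epimers at the C–Cl carbon) | CCCCCC1(OCCO1)CCCCC[C@H](CC2=CC(=O)C2Cl)OC(C)=O | intermediate
17 | (R)-1-(3-oxocyclobut-1-en-1-yl)-7-(2-pentyl-1,3-dioxolan-2-yl)heptan-2-yl acetate | CCCCCC1(OCCO1)CCCCC[C@H](CC2=CC(=O)C2)OC(C)=O | intermediate
18 | chloroacetaldehyde dimethyl acetal (2-chloro-1,1-dimethoxyethane) | COC(CCl)OC | starting material
19 | 1-chloro-2-methoxyethene (E/Z mixture) | COC=CCl | intermediate
20 | sodium methoxyacetylide | COC#[C-].[Na+] | intermediate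
21 | methoxyacetylene | COC#C | intermediate
22 | (R)-3-methylidene-1-oxo-10-(2-pentyl-1,3-dioxolan-2-yl)dec-1-en-5-yl acetate (vinylketene) | CCCCCC1(OCCO1)CCCCC[C@H](CC(=C)C=C=O)OC(C)=O | intermediate
23 | (4R)-2-(2-methoxy-4-oxocyclobut-2-en-1-yl)-9-(2-pentyl-1,3-dioxolan-2-yl)non-1-en-4-yl acetate (both epimers at the ring CH) | CCCCCC1(OCCO1)CCCCC[C@H](CC(=C)C2C(=O)C=C2OC)OC(C)=O | intermediate
24 | (3E,7R)-3-methoxy-5-methylidene-1-oxo-12-(2-pentyl-1,3-dioxolan-2-yl)dodeca-1,3-dien-7-yl acetate (dienylketene) | CCCCCC1(OCCO1)CCCCC[C@H](CC(=C)/C=C(/OC)C=C=O)OC(C)=O | intermediate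
25 | (R)-1-(3-methoxy-5-oxocyclohexa-1,3-dien-1-yl)-7-(2-pentyl-1,3-dioxolan-2-yl)heptan-2-yl acetate | CCCCCC1(OCCO1)CCCCC[C@H](CC2=CC(OC)=CC(=O)C2)OC(C)=O | intermediate
26 | (R)-1-(3-hydroxy-5-methoxyphenyl)-7-(2-pentyl-1,3-dioxolan-2-yl)heptan-2-yl acetate | CCCCCC1(OCCO1)CCCCC[C@H](Cc2cc(O)cc(OC)c2)OC(C)=O | intermediate
27 | (R)-1-(3-hydroxy-5-methoxyphenyl)-8-oxotridecan-2-yl acetate | CCCCCC(=O)CCCCC[C@H](Cc1cc(O)cc(OC)c1)OC(C)=O | target

**Step count**
Total steps: 11. Longest linear sequence: 10 (steps 1–8, 10 and 11). Step 9 is a one-step side branch.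

**Steps most likely to fail**

Risk 1, step 7. The unactivated terminal alkyne may add too slowly, so that ketene oligomerisation wins, and zinc salts together with the acid chloride may erode the dioxolane.
The fallback uses no chlorine and no zinc. It sets out from alkyne 12. N,N-dimethylacetamide is activated with Tf2O and 2,4,6-collidine in refluxing CH2Cl2 to N,N-dimethylketeniminium triflate F1. This adds to the alkyne in a [2+2] cycloaddition, with the iminium carbon bonding to the CH terminus, and gives the cyclobutenylidene-dimethyliminium triflate F2. Hydrolysis with aqueous NaHCO3 should then release cyclobutenone 17, where the route is rejoined, so step 8 is bypassed as well.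

Risk 2, step 10. The volatile ynol ether may be lost to polymerisation before it meets the vinylketene, and the vinylketene may be captured by the phenol as it forms. Base treatment to undo that acylation is ruled out by the acetate.
The fallback uses a capped, non-volatile ketenophile with a traceless blocking group. It sets out from sodium methoxyacetylide 20, which is suspended in Et2O after removal of NH3 and quenched with Me3SiCl instead of brine, giving 1-methoxy-2-(trimethylsilyl)acetylene F3. Heating F3 with 17 in refluxing toluene should run the same cascade, with the silicon-bearing carbon attacking the ketene carbonyl carbon. This gives the 4-silylated phenol F4, whose hydroxyl is shielded by the neighbouring silyl group. CF3CO2H in wet CH2Cl2 should then remove the silyl group by ipso-protonation at the position activated by both oxygens, and the dioxolane at the same time, so the route is rejoined at target 27.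

Risk 3, step 4. Facial selectivity may be insufficient with an unbranched aliphatic aldehyde, and the 1,7-keto aldehyde may undergo acid-promoted intramolecular aldol condensation.
The fallback separates bond formation from stereocontrol. It sets out from keto aldehyde 7. An aldehyde-selective Barbier propargylation (Zn dust, propargyl bromide, THF–sat. aq NH4Cl, 0 °C) gives racemic 12-hydroxypentadec-14-yn-6-one F5. Kinetic resolution follows with immobilised Candida antarctica lipase B and vinyl acetate in methyl tert-butyl ether, run slightly past half conversion. By the empirical size rule for secondary alcohols (long chain large, propargyl medium), the enzyme should acylate the (S)-enantiomer to (S)-10-oxopentadec-1-yn-4-yl acetate F6. The unreacted (R)-alcohol 10 is then separated by chromatography and re-enters the route at step 5. The same enzymatic treatment could also be used to scavenge the minor enantiomer from material made by step 4.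

**Further compounds**
F1 | step 7 | N,N-dimethylketeniminium triflate | C=C=[N+](C)C.[O-]S(=O)(=O)C(F)(F)F
F2 | step 7 | N-{3-[(2R)-2-acetoxy-7-(2-pentyl-1,3-dioxolan-2-yl)heptyl]cyclobut-2-en-1-ylidene}-N-methylmethanaminium triflate | CCCCCC1(OCCO1)CCCCC[C@H](CC2=CC(=[N+](C)C)C2)OC(C)=O.[O-]S(=O)(=O)C(F)(F)F
F3 | step 10 | 1-methoxy-2-(trimethylsilyl)acetylene | COC#C[Si](C)(C)C
F4 | step 10 | (R)-1-[3-hydroxy-5-methoxy-4-(trimethylsilyl)phenyl]-7-(2-pentyl-1,3-dioxolan-2-yl)heptan-2-yl acetate | CCCCCC1(OCCO1)CCCCC[C@H](Cc2cc(O)c([Si](C)(C)C)c(OC)c2)OC(C)=O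
F5 | step 4 | racemic 12-hydroxypentadec-14-yn-6-one | CCCCCC(=O)CCCCCC(O)CC#C
F6 | step 4 | (S)-10-oxopentadec-1-yn-4-yl acetate | CCCCCC(=O)CCCCC[C@@H](CC#C)OC(C)=O
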